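**At handover.** 3 questions stood for gamma and epsilon, and I left this note for the next person at the bench.

| flask | free monomer | initiator | remark | time |
|---|---|---|---|---|
| ochre | 0.010 M | 0.15 mM | run made earlier |  |
| green | 0.010 M | 0.69 mM | run made earlier |  |
| gamma | 0.010 M | 0.20 mM |  | 2.0 d |
| epsilon | 0.010 M | 0.80 mM |  | 2.0 d |

| run | time / h | monomer in chains / % | free monomer / % |
|---|---|---|---|
| ochre | 1.33 | 0.8 | 96.1 |
| ochre | 4.00 | 7.9 | 85.9 |
| ochre | 6.00 | 10.9 | 80.5 |
| ochre | 10.0 | 14.5 | 70.1 |
| ochre | 15.0 | 20.2 | 59.9 |
| ochre | 20.0 | 20.1 | 52.2 |
| ochre | 25.0 | 23.5 | 45.8 |
| green | 1.33 | 9.4 | 87.3 |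
| green | 4.00 | 25.6 | 67.6 |
| green | 6.00 | 29.6 | 60.3 |
| green | 10.0 | 38.6 | 48.8 |
| green | 15.0 | 45.0 | 40.4 |
| green | 20.0 | 46.4 | 34.8 |
| green | 25.0 | 46.0 | 29.3 |

(readings scatter by 1 percentage point)

1. which of the two ends with the longer chains by the average number of monomer units in a chain (chains begun, living or dead) ("neither" if they lie within 10%) (gamma / epsilon / neither)
2. average number of monomer units in a chain (chains begun, living or dead) at the end, gamma
3. average number of monomer units in a chain (chains begun, living or dead) at the end, epsilon

- the average divides the monomer in chains by the number of chains begun, living and dead together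
- the numbers in the tables scatter with a standard deviation of 1 percentage point
- steps under discussion: free monomer + initiator -> living end + monomer in chains; free monomer -> uncatalysed product; free monomer + living end -> monomer in chains + living end; 2 living end -> dead end
- the earlier runs do not show the number of chains; that part of a forecast is a guess

**Ceiling length.** I counted one chain begun per initiator charged, which the earlier runs do not show. I then divided free monomer charged by initiator charged: 50.0 for gamma, 12.5 for epsilon. This is the ceiling length, the units per chain if the whole charge of free monomer entered chains. On that count of chains, the average length is the ceiling times the share of the charged free monomer in chains.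

**Expected contents.** At its last reading ochre held 23.5% in chains and green 46.0%, while 30.7% of ochre was missing from both columns, which I took as uncatalysed product. Those shares gave me 11.8 units for gamma and 5.75 for epsilon. I held both as low: gamma had more initiator than ochre, epsilon more than green, and both ran longer.

**Do not touch.** Add no initiator: at the same free monomer, a larger initiator charge lowers the ceiling, as epsilon's stands below gamma's.

**The forecast.** It named gamma, with 16 units for gamma and 6.7 for epsilon, above my figures, on the view that “initiation finishes within a few hours”.

**The result.** Gamma gave 16.4 units and epsilon 6.92, so gamma had the longer chains and the forecast held. Initiator stood at 0% of its charge in gamma and 0% in epsilon after 2.00 d, with 32.9% and 55.4% of the charged free monomer in chains. The ceilings times these shares give 16.4 and 6.93.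

    free monomer + initiator → living end + monomer in chains (k = 1.50 M⁻¹ min⁻¹)
    free monomer → uncatalysed product (k = 3.10 × 10⁻⁴ min⁻¹)
    free monomer + living end → monomer in chains + living end, rate k3*[living end]*[free monomer] (k = 2.50 M⁻¹ min⁻¹)
    2 living end → dead end (k = 4.20 M⁻¹ min⁻¹)

**Second flask.** The neighbour is epsilon with 0.025 M free monomer. Its ceiling is 31.2, and epsilon's share makes that 17.3 units. The simulation gave 16.3, with 52.0% in chains.

The data are simulated on assumed constants; scatter was added.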